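**Retrosynthetic overview**

1. Both C‑prenyl groups (C8 and C3') are made last, by a double aromatic Claisen rearrangement of two O‑(1,1‑dimethylallyl) ethers, which also serve as the only phenol protection.
2. The C3–OH comes from Rubottom oxidation of a 4‑silyloxy‑2H‑chromene, anti to the C2 aryl group.
3. Key step: Rh‑catalysed enantioselective 1,4‑arylation of a 7‑alkoxychromone with an arylzinc, trapped as the enol silane. This dearomatises the γ‑pyrone ring and sets C2.
4. The two fragments come from 7‑hydroxychromone and 4‑bromophenol, each O‑alkylated with a reverse‑prenyl carbonate under Pd(0).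
5. Ring order: the benzopyranone (A/C) bicycle is bought intact and the B ring is attached at C2; no ring is constructed.

Assumption: 7‑hydroxychromone is purchased as a catalogue compound; the reverse‑prenyl carbonate is prepared (step 1) because it is not reliably stocked.

The target is the trans‑(2R,3R) dihydroflavonol; the (2S) enol silane and (2S)‑flavanone have the same spatial arrangement at C2 (the descriptor changes only through CIP priorities).

**Step 1**
Reactants: 1, 2‑methylbut‑3‑en‑2‑ol; 2, di‑tert‑butyl dicarbonate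
Product: 3, tert‑butyl 2‑methylbut‑3‑en‑2‑yl carbonate
Conditions: n‑BuLi, THF, 0 °C; then Boc2O, 0 °C → rt
Reagents that add atoms: Boc2O (compound 2), CC(C)(C)OC(=O)OC(=O)OC(C)(C)C
Why: Acylation of the tertiary lithium alkoxide with Boc2O (carbonate formation) gives the ionisable allyl donor for the next two steps.

**Step 2**
Reactants: 4, 7‑hydroxy‑4H‑chromen‑4‑one; 3, tert‑butyl 2‑methylbut‑3‑en‑2‑yl carbonate
Product: 5, 7‑[(2‑methylbut‑3‑en‑2‑yl)oxy]‑4H‑chromen‑4‑one
Conditions: Pd(PPh3)4 (3 mol %), THF, 0 °C, stopped at full conversion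
Reagents that add atoms: compound 3, C=CC(C)(C)OC(=O)OC(C)(C)C (delivers the C5H9 group; CO2 and t‑BuOH are lost)
Why: Tsuji–Trost O‑allylation; under kinetic control at 0 °C the phenoxide attacks the more substituted terminus of the 1,1‑dimethyl‑π‑allyl‑Pd cation, giving the tertiary (reverse‑prenyl) aryl ether.

**Step 3**
Reactants: 6, 4‑bromophenol; 3, tert‑butyl 2‑methylbut‑3‑en‑2‑yl carbonate
Product: 7, 1‑bromo‑4‑[(2‑methylbut‑3‑en‑2‑yl)oxy]benzene
Conditions: Pd(PPh3)4 (3 mol %), THF, 0 °C
Reagents that add atoms: compound 3, C=CC(C)(C)OC(=O)OC(C)(C)C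
Why: Same kinetic Tsuji–Trost reverse‑prenyl etherification; oxidative addition of the electron‑rich aryl bromide to Pd(0) is negligible at 0 °C.

**Step 4 (key step)**
Reactants: 7, 1‑bromo‑4‑[(2‑methylbut‑3‑en‑2‑yl)oxy]benzene (1.5 equiv); 5, 7‑[(2‑methylbut‑3‑en‑2‑yl)oxy]‑4H‑chromen‑4‑one
Product: 8, (2S)‑7‑[(2‑methylbut‑3‑en‑2‑yl)oxy]‑2‑{4‑[(2‑methylbut‑3‑en‑2‑yl)oxy]phenyl}‑4‑(trimethylsilyloxy)‑2H‑chromene
Conditions: 7, n‑BuLi, THF, −78 °C; ZnCl2, −78 → 20 °C; then 5, [RhCl(C2H4)2]2 (2.5 mol %), (S)‑BINAP (5.5 mol %), TMSCl (1.6 equiv), THF, 20 °C; cold NaHCO3/pentane work‑up, crude used directly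
Reagents that add atoms: chlorotrimethylsilane, C[Si](C)(C)Cl
Why: Proposed new method: Rh(I)/BINAP asymmetric 1,4‑addition of ArZnCl with TMSCl trapping is established for 4‑quinolones and 2,3‑dihydro‑4‑pyridones but not for chromones; here the aryl–Rh(I) species carbometalates C2=C3 of the chromone enantioface‑selectively and TMSCl silylates the oxa‑π‑allyl‑Rh enolate (catalyst turnover, no free enolate, so no β‑aryloxide ring opening or C2 racemisation), which dearomatises the pyrone and sets C2 as S (sense predicted from the (R)‑BINAP → (R) outcome with 4‑quinolones; the ligand antipode is used if CD shows the opposite).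

**Step 5**
Reactants: 8, the (2S) enol silane
Product: 9, (2R,3R)‑3‑hydroxy‑7‑[(2‑methylbut‑3‑en‑2‑yl)oxy]‑2‑{4‑[(2‑methylbut‑3‑en‑2‑yl)oxy]phenyl}chroman‑4‑one
Conditions: DMDO (1.05 equiv), acetone/CH2Cl2, −78 → −30 °C; then TBAF/AcOH (1:1), THF, 0 °C
Reagents that add atoms: dimethyldioxirane, CC1(C)OO1 (delivers the C3 oxygen)
Why: Rubottom oxidation; DMDO epoxidises the electron‑rich enol silane far faster than the two hindered monosubstituted vinyl groups and from the face anti to the C2 aryl, so after silyloxy‑epoxide opening the C3–OH is trans to the aryl (2R,3R).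

**Step 6**
Reactants: 9, the (2R,3R) bis(reverse‑prenyl) ether
Product: 10, 3‑hydroxyglabrol, (2R,3R)‑3,7‑dihydroxy‑2‑[4‑hydroxy‑3‑(3‑methylbut‑2‑enyl)phenyl]‑8‑(3‑methylbut‑2‑enyl)chroman‑4‑one
Conditions: degassed DMF, BHT (cat.), 120 °C, sealed tube, 2–3 h
Reagents that add atoms: none
Why: Double aromatic Claisen ([3,3]) rearrangement through ortho‑cyclohexadienones that re‑aromatise: the A‑ring ether migrates to C8 (C7=C8 bond fixation by the ring oxygen and C4 carbonyl, as in 7‑allyloxy‑chromanones, chromones and coumarins; a minor C6 isomer is separable), the B‑ring ether to either equivalent ortho position (C3'), and the neutral conditions leave C2 and C3 untouched.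

**Compound list**

1 | 2‑methylbut‑3‑en‑2‑ol | C=CC(C)(C)O | starting material
2 | di‑tert‑butyl dicarbonate | CC(C)(C)OC(=O)OC(=O)OC(C)(C)C | starting material
3 | tert‑butyl 2‑methylbut‑3‑en‑2‑yl carbonate | C=CC(C)(C)OC(=O)OC(C)(C)C | intermediate
4 | 7‑hydroxy‑4H‑chromen‑4‑one | O=c1ccoc2cc(O)ccc12 | starting material
5 | 7‑[(2‑methylbut‑3‑en‑2‑yl)oxy]‑4H‑chromen‑4‑one | C=CC(C)(C)Oc1ccc2c(c1)occc2=O | intermediate
6 | 4‑bromophenol | Oc1ccc(Br)cc1 | starting material
7 | 1‑bromo‑4‑[(2‑methylbut‑3‑en‑2‑yl)oxy]benzene | C=CC(C)(C)Oc1ccc(Br)cc1 | intermediate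
8 | (2S)‑7‑[(2‑methylbut‑3‑en‑2‑yl)oxy]‑2‑{4‑[(2‑methylbut‑3‑en‑2‑yl)oxy]phenyl}‑4‑(trimethylsilyloxy)‑2H‑chromene | C=CC(C)(C)Oc1ccc(cc1)[C@H]1Oc2cc(OC(C)(C)C=C)ccc2C(O[Si](C)(C)C)=C1 | intermediate
9 | (2R,3R)‑3‑hydroxy‑7‑[(2‑methylbut‑3‑en‑2‑yl)oxy]‑2‑{4‑[(2‑methylbut‑3‑en‑2‑yl)oxy]phenyl}chroman‑4‑one | C=CC(C)(C)Oc1ccc(cc1)[C@H]1Oc2cc(OC(C)(C)C=C)ccc2C(=O)[C@@H]1O | intermediate
10 | 3‑hydroxyglabrol | CC(C)=CCc1cc([C@H]2Oc3c(ccc(O)c3CC=C(C)C)C(=O)[C@@H]2O)ccc1O | target

**Totals**

Total steps: 6. Longest linear sequence: 5 (steps 1 → 2 → 4 → 5 → 6).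

**Three steps most likely to fail**

1. Step 4 (chromone is untested in the ArZnCl/TMSCl manifold; Rh(I) may ionise the tertiary allyl aryl ethers; ee is unproven). Fallback: convert 7 to the arylboronic acid (n‑BuLi, B(OiPr)3) and use the established base‑free Rh/electron‑poor biaryl‑bisphosphine 1,4‑addition of arylboronic acids to chromones to isolate the (2S)‑flavanone, then form 8 separately by LiHMDS/TMSCl internal‑quench silylation at −78 °C.
2. Step 6 (C8 versus C6 regiochemistry, loss of isoprene from the tertiary ethers, thermal epimerisation of the ketol). Fallback: move the rearrangements ahead of the key step. Claisen on 5 alone gives 7‑hydroxy‑8‑prenylchromone and on 7 alone gives 4‑bromo‑2‑prenylphenol; protect both as TBS ethers, carry out the arylation, hydroxylate with an alkene‑tolerant enolate oxidant (Davis oxaziridine), and finish with fluoride deprotection.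
3. Step 5 (incomplete anti selectivity, competing vinyl epoxidation, acid‑labile ethers). Fallback: replace the epoxidation by enolate hydroxylation: regenerate the lithium enolate from 8 with MeLi at −78 °C and oxidise it with a Davis N‑sulfonyloxaziridine, which does not react with alkenes and is delivered anti to the C2 aryl.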